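## Retrosynthetic overview

1. The three esters are put on last; the 2α- and 6α-carbinols come from a 2,6-diketone by hydride delivery from the C4 hydroxyl.
2. The C10 oxygen and the C8=C9 alkene come from a 2,4-dienone by α-face γ,δ-epoxidation and SmI2 opening of the vinylogous epoxy ketone.
3. The dienone is the hydrolysed form of a 4-methoxy-cycloheptatriene (an azulenone); the C4 hydroxyl is carried up to that point as a C–B bond.
4. Key disconnection (C1–C5 and C1–C10): intramolecular Buchner reaction of an aryl α-diazo ketone. The cyclopentanone and, by norcaradiene ring expansion of the arene, the seven-membered ring form in the same operation; no other ring of the skeleton is made before or after it.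
5. The diazo ketone comes from a (Z)-β-aryl enone by copper-catalysed enantioselective β-borylation (sets C4, the only catalyst-controlled centre) and diazo transfer; the enone comes from m-cresol and ethyl isobutyrylacetate through a coumarin.

Conventions: positions use daucane numbering (C1 = ring-fusion carbon with CH3; C2–C4 = rest of the five-membered ring, C4 bearing OH and isopropyl; C5 = ring-fusion CH; C6–C10 = rest of the seven-membered ring). β is the face of the C1 methyl, α the opposite face. Bpin = 4,4,5,5-tetramethyl-1,3,2-dioxaborolan-2-yl.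

The ligand antipode in step 4 is chosen so that the (S)-boronate is formed; the sense is checked on the first run.

## Route

Step 1
Reactants: 1 m-cresol (3-methylphenol); 2 ethyl 4-methyl-3-oxopentanoate
Product: 3 7-methyl-4-(propan-2-yl)-2H-chromen-2-one
Conditions: conc. H2SO4, 0 °C → rt
Reagents that add atoms: none
Why: Pechmann condensation, in which transesterification and acid-mediated ring closure at the cresol position ortho to OH and para to CH3 give the 7-methyl-4-isopropylcoumarin (no stereocentre).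

Step 2
Reactants: 3 7-methyl-4-(propan-2-yl)coumarin
Product: 4 methyl (2Z)-3-(2-methoxy-4-methylphenyl)-4-methylpent-2-enoate
Conditions: KOH (2.2 equiv), DMSO/H2O, rt; then MeI (3 equiv), rt, dark
Reagents that add atoms: potassium hydroxide [K+].[OH-]; iodomethane CI
Why: Lactone hydrolysis to the coumarinate dianion followed by double O-methylation (Williamson ether synthesis and carboxylate alkylation) traps the ring-opened form, so the cis aryl/carbonyl relationship of the lactone is kept as the (Z)-alkene.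

Step 3
Reactants: 4 methyl (2Z)-3-(2-methoxy-4-methylphenyl)-4-methylpent-2-enoate
Product: 6 (4Z)-5-(2-methoxy-4-methylphenyl)-6-methylhept-4-en-3-one, via Weinreb amide 5 (not isolated)
Conditions: MeNHOMe·HCl, iPrMgCl, THF, −20 °C; then EtMgBr, −20 → 0 °C; aq NH4Cl
Reagents that add atoms: ethylmagnesium bromide CC[Mg]Br; N,O-dimethylhydroxylamine hydrochloride CNOC.Cl (its atoms stay only in 5)
Why: One-pot Weinreb ketone synthesis, in which the chelated tetrahedral adduct of 5 with EtMgBr collapses only on work-up, so the ethyl ketone forms without over-addition and without touching the alkene geometry.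

Step 4
Reactants: 6 (4Z)-5-(2-methoxy-4-methylphenyl)-6-methylhept-4-en-3-one
Product: 7 (5S)-5-(2-methoxy-4-methylphenyl)-6-methyl-5-(Bpin)heptan-3-one
Conditions: CuCl (5 mol %), NaOtBu (10 mol %), the Josiphos ligand 1-[2-(diphenylphosphino)ferrocenyl]ethyldicyclohexylphosphine, (C5H5)Fe[C5H3(PPh2)CH(CH3)PCy2] (6 mol %, the enantiomer that gives the (S)-boronate), B2pin2 (1.3 equiv), MeOH (2 equiv), THF, 0 °C → rt
Reagents that add atoms: bis(pinacolato)diboron CC1(C)OB(OC1(C)C)B1OC(C)(C)C(C)(C)O1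
Why: Copper-catalysed enantioselective conjugate borylation of a β,β-disubstituted enone, in which the chiral ligand–Cu–Bpin species adds to one face of the alkene and MeOH protonates the copper enolate, setting the fully substituted C4 centre as a C–B bond that serves as a hydroxyl surrogate with no O–H or lone pair to trap the later carbenoid.

Step 5
Reactants: 7 (5S)-5-(2-methoxy-4-methylphenyl)-6-methyl-5-(Bpin)heptan-3-one
Product: 9 (5S)-2-diazo-5-(2-methoxy-4-methylphenyl)-6-methyl-5-(Bpin)heptan-3-one, via trifluoroacetyl diketone 8 (not isolated)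
Conditions: LiN(SiMe3)2, THF, −78 °C; CF3CO2CH2CF3; then MsN3, Et3N, H2O (1 equiv), MeCN, rt
Reagents that add atoms: methanesulfonyl azide CS(=O)(=O)N=[N+]=[N-]; 2,2,2-trifluoroethyl trifluoroacetate O=C(OCC(F)(F)F)C(F)(F)F (its atoms stay only in 8)
Why: Detrifluoroacetylative diazo transfer (Regitz-type), in which kinetic enolisation takes place on the ethyl side because the other α-CH2 is neopentyl, and the activated carbon then accepts N2 with loss of the trifluoroacetyl group while C4 is untouched.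

Step 6
Reactants: 9 (5S)-2-diazo-5-(2-methoxy-4-methylphenyl)-6-methyl-5-(Bpin)heptan-3-one
Product: 11 (3S,8aR)-4-methoxy-6,8a-dimethyl-3-(propan-2-yl)-3-(Bpin)-3,8a-dihydroazulen-1(2H)-one, via norcaradiene 10 (not isolated)
Conditions: Rh2(O2CCH(OH)Ph)4 (1 mol %), CH2Cl2, 40 °C, slow addition of 9 at high dilution
Reagents that add atoms: none
Why: Intramolecular Buchner reaction, in which the rhodium carbenoid adds across the ipso/unsubstituted-ortho bond of the arene (closing the cyclopentanone) and norcaradiene 10 opens by 6π-electrocyclic ring opening to the cycloheptatriene (the seven-membered ring), the quaternary C1 centre being set by C4 because the reacting conformer keeps the isopropyl group away from the ortho-methoxy group and so places the new CH3 cis to boron; α-methyl diazoketones of this type are known to cyclise under rhodium carboxylate catalysis.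

Step 7
Reactants: 11 (3S,8aR)-4-methoxy-6,8a-dimethyl-3-(propan-2-yl)-3-(Bpin)-3,8a-dihydroazulen-1(2H)-one
Product: 13 (3R,3aR,8aR)-3-hydroxy-6,8a-dimethyl-3-(propan-2-yl)-2,3,3a,8a-tetrahydroazulene-1,4-dione, via boryl dienone 12 (not isolated)
Conditions: 1 M HCl (cat.), THF/H2O, 0 °C; then NaBO3·4H2O (4 equiv), 0 °C → rt
Reagents that add atoms: water O; sodium perborate tetrahydrate [Na+].[O-]OB=O.O.O.O.O
Why: Acid-catalysed enol ether hydrolysis (protonation at C5, water at C6) gives the 2,4-dienone, whose epimerisable C5–H settles trans to the angular methyl (isopropyl and C6 trans on the cyclopentane), and perborate oxidation of the tertiary C–B bond then proceeds with retention to the C4 alcohol; keeping boron until C6 is a ketone avoids acid ionisation of an allylic C4–O bond next to the enol ether.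

Step 8
Reactants: 13 (3R,3aR,8aR)-3-hydroxy-6,8a-dimethyl-3-(propan-2-yl)-2,3,3a,8a-tetrahydroazulene-1,4-dione
Product: 14 (3R,3aR,7R,8S,8aS)-7,8-epoxy-3-hydroxy-6,8a-dimethyl-3-(propan-2-yl)-2,3,3a,7,8,8a-hexahydroazulene-1,4-dione
Conditions: dimethyldioxirane (1.5 equiv, acetone solution), CH2Cl2, 0 °C
Reagents that add atoms: dimethyldioxirane CC1(C)OO1
Why: Electrophilic epoxidation takes the more electron-rich γ,δ-alkene (C9=C10) of the dienone on the α-face, opposite the axial angular methyl on the adjacent C1, which fixes the C10–O configuration.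

Step 9
Reactants: 14 (3R,3aR,7R,8S,8aS)-7,8-epoxy-3-hydroxy-6,8a-dimethyl-3-(propan-2-yl)-2,3,3a,7,8,8a-hexahydroazulene-1,4-dione
Product: 16 (3R,3aR,8R,8aS)-3-hydroxy-6,8a-dimethyl-1,4-dioxo-3-(propan-2-yl)-1,2,3,3a,4,5,8,8a-octahydroazulen-8-yl acetate, via hydroxy enone 15 (not isolated)
Conditions: SmI2 (2.3 equiv), MeOH (2 equiv), THF, −78 °C; then Ac2O, pyridine, −78 → 0 °C
Reagents that add atoms: acetic anhydride CC(=O)OC(C)=O
Why: SmI2 reduction of a γ,δ-epoxy enone (vinylogous epoxy ketone opening) cleaves the allylic C9–O bond, the samarium dienolate is protonated at C7 to leave the deconjugated C8=C9 alkene with the C10 oxygen in place, and in-flask acetylation caps the C10 alkoxide so that it cannot direct the next reduction.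

Step 10
Reactants: 16 (3R,3aR,8R,8aS)-3-hydroxy-6,8a-dimethyl-1,4-dioxo-3-(propan-2-yl)-1,2,3,3a,4,5,8,8a-octahydroazulen-8-yl acetate
Product: 17 (1S,3R,3aS,4S,8R,8aR)-1,3,4-trihydroxy-6,8a-dimethyl-3-(propan-2-yl)-1,2,3,3a,4,5,8,8a-octahydroazulen-8-yl acetate
Conditions: Me4NBH(OAc)3 (6 equiv), MeCN/AcOH 1:1, −30 → −10 °C
Reagents that add atoms: none
Why: Evans–Saksena hydroxyl-directed reduction, in which the alkoxy(acetoxy)borohydride formed at the β-oriented C4–OH delivers hydride intramolecularly to the β-face of both flanking ketones and gives the 2α- and 6α-alcohols (1,3-anti to C4–OH) under non-basic conditions that spare the β,γ-enone and the allylic acetate.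

Step 11
Reactants: 17 (1S,3R,3aS,4S,8R,8aR)-1,3,4-trihydroxy-6,8a-dimethyl-3-(propan-2-yl)-1,2,3,3a,4,5,8,8a-octahydroazulen-8-yl acetate; 18 3,4-dimethoxybenzoyl chloride
Product: 19 (1S,3R,3aS,4S,8R,8aR)-8-acetoxy-1,3-dihydroxy-6,8a-dimethyl-3-(propan-2-yl)-1,2,3,3a,4,5,8,8a-octahydroazulen-4-yl 3,4-dimethoxybenzoate
Conditions: 18 (1.1 equiv), pyridine, DMAP (0.1 equiv), CH2Cl2, −20 → 0 °C
Reagents that add atoms: none
Why: DMAP-catalysed esterification, in which the C6–OH (flanked by CH and CH2) reacts ahead of the neopentyl C2–OH beside the quaternary C1 and of the tertiary C4–OH.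

Step 12
Reactants: 19 (1S,3R,3aS,4S,8R,8aR)-8-acetoxy-1,3-dihydroxy-6,8a-dimethyl-3-(propan-2-yl)-1,2,3,3a,4,5,8,8a-octahydroazulen-4-yl 3,4-dimethoxybenzoate
Product: 20 (1S,3R,3aS,4S,8R,8aR)-1,8-diacetoxy-3-hydroxy-6,8a-dimethyl-3-(propan-2-yl)-1,2,3,3a,4,5,8,8a-octahydroazulen-4-yl 3,4-dimethoxybenzoate (CNP0320758.1)
Conditions: Ac2O, pyridine, DMAP, CH2Cl2, rt
Reagents that add atoms: acetic anhydride CC(=O)OC(C)=O
Why: DMAP-catalysed acetylation of the remaining secondary C2–OH; the hindered tertiary C4–OH does not react at room temperature.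

## Compound list

1 | 3-methylphenol (m-cresol) | Cc1cccc(O)c1 | starting material
2 | ethyl 4-methyl-3-oxopentanoate | CCOC(=O)CC(=O)C(C)C | starting material
3 | 7-methyl-4-(propan-2-yl)-2H-chromen-2-one | Cc1ccc2c(c1)OC(=O)C=C2C(C)C | intermediate
4 | methyl (2Z)-3-(2-methoxy-4-methylphenyl)-4-methylpent-2-enoate | COC(=O)/C=C(/C(C)C)c1ccc(C)cc1OC | intermediate
5 | (2Z)-N-methoxy-3-(2-methoxy-4-methylphenyl)-N,4-dimethylpent-2-enamide | CON(C)C(=O)/C=C(/C(C)C)c1ccc(C)cc1OC | intermediate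
6 | (4Z)-5-(2-methoxy-4-methylphenyl)-6-methylhept-4-en-3-one | CCC(=O)/C=C(/C(C)C)c1ccc(C)cc1OC | intermediate
7 | (5S)-5-(2-methoxy-4-methylphenyl)-6-methyl-5-(4,4,5,5-tetramethyl-1,3,2-dioxaborolan-2-yl)heptan-3-one | CCC(=O)C[C@@](B1OC(C)(C)C(C)(C)O1)(C(C)C)c1ccc(C)cc1OC | intermediate
8 | (6S)-1,1,1-trifluoro-6-(2-methoxy-4-methylphenyl)-3,7-dimethyl-6-(Bpin)octane-2,4-dione (both C3 epimers; lithium enolate in the flask) | CC(C(=O)C(F)(F)F)C(=O)C[C@@](B1OC(C)(C)C(C)(C)O1)(C(C)C)c1ccc(C)cc1OC | intermediate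
9 | (5S)-2-diazo-5-(2-methoxy-4-methylphenyl)-6-methyl-5-(Bpin)heptan-3-one | CC(=[N+]=[N-])C(=O)C[C@@](B1OC(C)(C)C(C)(C)O1)(C(C)C)c1ccc(C)cc1OC | intermediate
10 | norcaradiene valence isomer of 11 (cyclopropane joining C1, C5 and C10; diene C6=C7–C8=C9; C1 methyl cis to Bpin) | COC1=CC(C)=C[C@@H]2[C@@]3(C)C(=O)C[C@@](B4OC(C)(C)C(C)(C)O4)(C(C)C)[C@@]123 | intermediate
11 | (3S,8aR)-4-methoxy-6,8a-dimethyl-3-(propan-2-yl)-3-(Bpin)-3,8a-dihydroazulen-1(2H)-one | COC1=C2[C@](B3OC(C)(C)C(C)(C)O3)(C(C)C)CC(=O)[C@]2(C)C=CC(C)=C1 | intermediate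
12 | (3S,3aS,8aR)-6,8a-dimethyl-3-(propan-2-yl)-3-(Bpin)-2,3,3a,8a-tetrahydroazulene-1,4-dione | O=C1C=C(C)C=C[C@@]2(C)C(=O)C[C@@](B3OC(C)(C)C(C)(C)O3)(C(C)C)[C@H]12 | intermediate
13 | (3R,3aR,8aR)-3-hydroxy-6,8a-dimethyl-3-(propan-2-yl)-2,3,3a,8a-tetrahydroazulene-1,4-dione | O=C1C=C(C)C=C[C@@]2(C)C(=O)C[C@@](O)(C(C)C)[C@H]12 | intermediate
14 | (3R,3aR,7R,8S,8aS)-7,8-epoxy-3-hydroxy-6,8a-dimethyl-3-(propan-2-yl)-2,3,3a,7,8,8a-hexahydroazulene-1,4-dione | O=C1C=C(C)[C@H]3O[C@H]3[C@@]2(C)C(=O)C[C@@](O)(C(C)C)[C@H]12 | intermediate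
15 | (3R,3aR,8R,8aS)-3,8-dihydroxy-6,8a-dimethyl-3-(propan-2-yl)-2,3,3a,5,8,8a-hexahydroazulene-1,4-dione | O=C1CC(C)=C[C@@H](O)[C@@]2(C)C(=O)C[C@@](O)(C(C)C)[C@H]12 | intermediate
16 | (3R,3aR,8R,8aS)-3-hydroxy-6,8a-dimethyl-1,4-dioxo-3-(propan-2-yl)-1,2,3,3a,4,5,8,8a-octahydroazulen-8-yl acetate | O=C1CC(C)=C[C@@H](OC(C)=O)[C@@]2(C)C(=O)C[C@@](O)(C(C)C)[C@H]12 | intermediate
17 | (1S,3R,3aS,4S,8R,8aR)-1,3,4-trihydroxy-6,8a-dimethyl-3-(propan-2-yl)-1,2,3,3a,4,5,8,8a-octahydroazulen-8-yl acetate | O[C@H]1CC(C)=C[C@@H](OC(C)=O)[C@@]2(C)[C@@H](O)C[C@@](O)(C(C)C)[C@H]12 | intermediate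
18 | 3,4-dimethoxybenzoyl chloride | COc1ccc(C(=O)Cl)cc1OC | starting material
19 | (1S,3R,3aS,4S,8R,8aR)-8-acetoxy-1,3-dihydroxy-6,8a-dimethyl-3-(propan-2-yl)-1,2,3,3a,4,5,8,8a-octahydroazulen-4-yl 3,4-dimethoxybenzoate | COc1ccc(C(=O)O[C@H]2CC(C)=C[C@@H](OC(C)=O)[C@@]3(C)[C@@H](O)C[C@@](O)(C(C)C)[C@H]23)cc1OC | intermediate
20 | (1S,3R,3aS,4S,8R,8aR)-1,8-diacetoxy-3-hydroxy-6,8a-dimethyl-3-(propan-2-yl)-1,2,3,3a,4,5,8,8a-octahydroazulen-4-yl 3,4-dimethoxybenzoate | COc1ccc(C(=O)O[C@H]2CC(C)=C[C@@H](OC(C)=O)[C@@]3(C)[C@@H](OC(C)=O)C[C@@](O)(C(C)C)[C@H]23)cc1OC | target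

## Step count and weak points

Total step count: 12. Longest linear sequence: 12 (1 and 2 to 20; 18 is bought).

The three steps most likely to fail:

**Step 6 (Buchner ring formation).** The risks are a 1,2-hydride shift of the α-methyl carbenoid to a vinyl ketone, 1,5 C–H insertion into the isopropyl methine, and incomplete control of C1 against C4. The fallback sets out from 4 and comes back at 11; it uses a terminal diazo ketone and installs the angular methyl afterwards. The one-pot sequence of step 3, run with MeMgBr in place of EtMgBr, gives (through 5) (3Z)-4-(2-methoxy-4-methylphenyl)-5-methylhex-3-en-2-one F4. The borylation of step 4 gives (4S)-4-(2-methoxy-4-methylphenyl)-5-methyl-4-(Bpin)hexan-2-one F5. LiN(SiMe3)2 and CF3CO2CH2CF3 give (6S)-1,1,1-trifluoro-6-(2-methoxy-4-methylphenyl)-7-methyl-6-(Bpin)octane-2,4-dione F6 (not isolated), and MsN3 turns it into (4S)-1-diazo-4-(2-methoxy-4-methylphenyl)-5-methyl-4-(Bpin)hexan-2-one F7, which has no β-hydrogen to shift and belongs to the best-behaved substrate class for this cyclisation. Rh2(OAc)4 in CH2Cl2 gives, through the norcaradiene F8, (3S,8aR)-4-methoxy-6-methyl-3-(propan-2-yl)-3-(Bpin)-3,8a-dihydroazulen-1(2H)-one F9, whose C8a configuration does not matter. KN(SiMe3)2 then MeI (THF, −78 °C) methylates the doubly activated C8a of the planar extended enolate on the face away from the isopropyl group and gives 11.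

**Step 4 (enantioselective borylation of the hindered enone).** The risk is low conversion or low selectivity because the β-carbon carries both an isopropyl and an ortho-substituted aryl group. The fallback sets out from 4 and comes back at 9; it moves the borylation to the ester, the better-behaved substrate class, and makes the diazo ketone by acylation of a diazoalkane instead of diazo transfer. The same CuCl/ligand/B2pin2/MeOH system on 4, with ligand of the appropriate handedness, gives methyl (3S)-3-(2-methoxy-4-methylphenyl)-4-methyl-3-(Bpin)pentanoate F1. LiOH in THF/H2O gives (3S)-3-(2-methoxy-4-methylphenyl)-4-methyl-3-(Bpin)pentanoic acid F2. Isobutyl chloroformate and N-methylmorpholine give the mixed isobutyl carbonic anhydride F3 (not isolated), which acylates diazoethane (Et2O, −10 °C) to give 9.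

**Step 11 (selective acylation of C6–OH over C2–OH).** The risk is that the two secondary alcohols are not distinguished well enough. The fallback sets out from 14 and comes back at 20; it reduces and acylates the two carbinols at different stages so that only one secondary hydroxyl is ever free at the end. Me4NBH(OAc)3 (1.5 equiv, MeCN/AcOH, −40 °C) reduces only the saturated C2 ketone of 14, not the conjugated one, to give (1S,3R,3aR,7R,8S,8aR)-7,8-epoxy-1,3-dihydroxy-6,8a-dimethyl-3-(propan-2-yl)-2,3,3a,7,8,8a-hexahydroazulen-4(1H)-one F10. SmI2/MeOH (THF, −78 °C) gives (1S,3R,3aR,8R,8aR)-1,3,8-trihydroxy-6,8a-dimethyl-3-(propan-2-yl)-2,3,3a,5,8,8a-hexahydroazulen-4(1H)-one F11. Ac2O, pyridine and catalytic DMAP at 0 °C give (1S,3R,3aR,8R,8aR)-3-hydroxy-6,8a-dimethyl-4-oxo-3-(propan-2-yl)-1,2,3,3a,4,5,8,8a-octahydroazulene-1,8-diyl diacetate F12. Me4NBH(OAc)3 gives (1S,3R,3aS,4S,8R,8aR)-3,4-dihydroxy-6,8a-dimethyl-3-(propan-2-yl)-1,2,3,3a,4,5,8,8a-octahydroazulene-1,8-diyl diacetate F13, and 18 with pyridine/DMAP then gives 20.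

## Further compounds

F1 | step 4 | methyl (3S)-3-(2-methoxy-4-methylphenyl)-4-methyl-3-(4,4,5,5-tetramethyl-1,3,2-dioxaborolan-2-yl)pentanoate | COC(=O)C[C@@](B1OC(C)(C)C(C)(C)O1)(C(C)C)c1ccc(C)cc1OC
F2 | step 4 | (3S)-3-(2-methoxy-4-methylphenyl)-4-methyl-3-(4,4,5,5-tetramethyl-1,3,2-dioxaborolan-2-yl)pentanoic acid | OC(=O)C[C@@](B1OC(C)(C)C(C)(C)O1)(C(C)C)c1ccc(C)cc1OC
F3 | step 4 | (3S)-3-(2-methoxy-4-methylphenyl)-4-methyl-3-(Bpin)pentanoic isobutyl carbonic anhydride | CC(C)COC(=O)OC(=O)C[C@@](B1OC(C)(C)C(C)(C)O1)(C(C)C)c1ccc(C)cc1OC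
F4 | step 6 | (3Z)-4-(2-methoxy-4-methylphenyl)-5-methylhex-3-en-2-one | CC(=O)/C=C(/C(C)C)c1ccc(C)cc1OC
F5 | step 6 | (4S)-4-(2-methoxy-4-methylphenyl)-5-methyl-4-(Bpin)hexan-2-one | CC(=O)C[C@@](B1OC(C)(C)C(C)(C)O1)(C(C)C)c1ccc(C)cc1OC
F6 | step 6 | (6S)-1,1,1-trifluoro-6-(2-methoxy-4-methylphenyl)-7-methyl-6-(Bpin)octane-2,4-dione | O=C(CC(=O)C(F)(F)F)C[C@@](B1OC(C)(C)C(C)(C)O1)(C(C)C)c1ccc(C)cc1OC
F7 | step 6 | (4S)-1-diazo-4-(2-methoxy-4-methylphenyl)-5-methyl-4-(Bpin)hexan-2-one | [N-]=[N+]=CC(=O)C[C@@](B1OC(C)(C)C(C)(C)O1)(C(C)C)c1ccc(C)cc1OC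
F8 | step 6 | norcaradiene valence isomer of F9 (cyclopropane joining C1, C5 and C10) | COC1=CC(C)=C[C@@H]2[C@H]3C(=O)C[C@@](B4OC(C)(C)C(C)(C)O4)(C(C)C)[C@@]123
F9 | step 6 | (3S,8aR)-4-methoxy-6-methyl-3-(propan-2-yl)-3-(Bpin)-3,8a-dihydroazulen-1(2H)-one | COC1=C2[C@](B3OC(C)(C)C(C)(C)O3)(C(C)C)CC(=O)[C@@H]2C=CC(C)=C1
F10 | step 11 | (1S,3R,3aR,7R,8S,8aR)-7,8-epoxy-1,3-dihydroxy-6,8a-dimethyl-3-(propan-2-yl)-2,3,3a,7,8,8a-hexahydroazulen-4(1H)-one | O=C1C=C(C)[C@H]3O[C@H]3[C@@]2(C)[C@@H](O)C[C@@](O)(C(C)C)[C@H]12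
F11 | step 11 | (1S,3R,3aR,8R,8aR)-1,3,8-trihydroxy-6,8a-dimethyl-3-(propan-2-yl)-2,3,3a,5,8,8a-hexahydroazulen-4(1H)-one | O=C1CC(C)=C[C@@H](O)[C@@]2(C)[C@@H](O)C[C@@](O)(C(C)C)[C@H]12
F12 | step 11 | (1S,3R,3aR,8R,8aR)-3-hydroxy-6,8a-dimethyl-4-oxo-3-(propan-2-yl)-1,2,3,3a,4,5,8,8a-octahydroazulene-1,8-diyl diacetate | O=C1CC(C)=C[C@@H](OC(C)=O)[C@@]2(C)[C@@H](OC(C)=O)C[C@@](O)(C(C)C)[C@H]12
F13 | step 11 | (1S,3R,3aS,4S,8R,8aR)-3,4-dihydroxy-6,8a-dimethyl-3-(propan-2-yl)-1,2,3,3a,4,5,8,8a-octahydroazulene-1,8-diyl diacetate | O[C@H]1CC(C)=C[C@@H](OC(C)=O)[C@@]2(C)[C@@H](OC(C)=O)C[C@@](O)(C(C)C)[C@H]12
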